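I began with the easy step, reading the summer run down its rows; it stands here with the new flask and the questions.

- summer: starting material 10 mM; second substrate 0.50 equiv; partner 1.8 equiv; free catalyst 3.8 mol%; run made earlier
- flask: starting material 10 mM; second substrate 0.500 equiv; partner 1.20 equiv; free catalyst 3.8 mol%; time 6.0 d

- summer (time / h: target / %): 1.33: 7.9; 4.00: 19.8; 6.00: 25.6; 10.0: 30.6; 15.0: 32.7

(readings scatter by 0.5 percentage points)

- the numbers in the tables scatter with a standard deviation of 0.5 percentage points

1. how much target there is at 6.0 d, in percent of the starting material charged
2. amount of target if the flask were left three thousand times as long, in percent of the starting material charged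

The first row gained 7.9% in 1.33 h, and the last row gained 2.1 points in 5.00 h, so the rate of making target fell by a factor of 14.1. Starting material, counted as charge less target, fell to 67.3%, a factor of 1.49, far less than the fall in rate. So I looked for the fade in partner or catalyst. The asked time is 9.60 times the last reading, so I expected this flask to have stopped as well.

The last row gives 18.2% for the partner's yield, the target made per partner charged. Holding that yield fixed, since both flasks share their starting material and catalyst charges, I reckoned 21.8% from 1.20 equiv of partner. The forecast stood higher than my reckoning, at 35% and 37%, holding that “the target should stay near that plateau if it is equilibrium”.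

The flask gave 26.3% at the asked time, and 26.3% for the long wait of the second question.

    partner + catalyst intermediate B → free catalyst + second product (k = 3.30 M⁻¹ min⁻¹)
    second substrate + free catalyst ⇌ catalyst intermediate B (K = 360 M⁻¹, k = 7.30 M⁻¹ min⁻¹)
    starting material + free catalyst ⇌ catalyst intermediate A (K = 42.0 M⁻¹, k = 6.20 M⁻¹ min⁻¹)
    partner + catalyst intermediate A → free catalyst + target (k = 29.0 M⁻¹ min⁻¹)
    second substrate + free catalyst → spent catalyst (k = 0.330 M⁻¹ min⁻¹)
    partner → decomposed reagent (k = 0.00250 min⁻¹)

The flask's partner's yield was 21.9%, above the summer run's 18.2%, and the neighbour at 40 mM of starting material, with the same equivalents, reached 45.0%. By 6.00 d the flask's partner, charged in excess of the starting material and first to run out, stood at 0%, with 8.09 mM of decomposed reagent formed and 73.7% of the starting material unused. Ten times the time left target at 26.3%, and what still moved was the catalyst, spent catalyst going from 98.0% to 100%.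

The earlier runs and the new flask were computed for an exercise; noise was put on by code.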